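**Assumptions:** The target has no stereocentres, so "single enantiomer" does not apply. Its only stereo-element is the E enone C=C, which is set in Step 1. 1-(5-Bromo-2,4-dihydroxyphenyl)ethanone (3) is taken as commercial. If it is not, it is one step from 2',4'-dihydroxyacetophenone by NBS bromination at C5.

## Retrosynthesis
1. Target **1** is the bis-C-prenylated 2',4',4-trihydroxychalcone. Both aryl–prenyl C–C bonds are cut by an α-selective Suzuki–Miyaura coupling with prenyl-Bpin **5**, which gives dibromochalcone **2**.
2. The enone C=C of **2** is cut by Claisen–Schmidt condensation into acetophenone **3** and aldehyde **4**.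
3. No rings are formed, because the target is acyclic.
4. The enone is built first and the prenyl groups are installed last. Prenyl-Bpin would allylborate the aldehyde if the coupling were done before condensation.
5. The bromine atoms fix the prenyl regiochemistry (C5' on ring A, C3 on ring B). Direct prenylation of resacetophenone would give C3'/C5' mixtures.

## Route

**Step 1**
Reactants: **3** 1-(5-bromo-2,4-dihydroxyphenyl)ethanone; **4** 3-bromo-4-hydroxybenzaldehyde
Product: **2** (E)-1-(5-bromo-2,4-dihydroxyphenyl)-3-(3-bromo-4-hydroxyphenyl)prop-2-en-1-one
Conditions: KOH (6 equiv), EtOH/H2O, rt, 24–48 h; then cold 1 M HCl to pH ~3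
Reagents that add atoms: none
Why: This is a Claisen–Schmidt (aldol/E1cB) condensation. Excess base converts the phenols to phenoxides, so only the acetyl CH3 is enolised, and the E-enone forms as the thermodynamic product (this sets the alkene geometry). The Ar–Br bonds survive KOH at rt.

**Step 2**
Reactants: **2** dibromochalcone; **5** prenyl-Bpin (3 equiv)
Product: **1** Stipulin
Conditions: Pd2(dba)3 (2.5 mol%), t-BuXPhos (10 mol%), K3PO4 (6 equiv), THF/H2O 10:1, 60 °C, 12 h
Reagents that add atoms: prenylBpin, 2-(3-methylbut-2-en-1-yl)-4,4,5,5-tetramethyl-1,3,2-dioxaborolane, `CC(C)=CCB1OC(C)(C)C(C)(C)O1`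
Why: This is a ligand-controlled α-selective Suzuki–Miyaura allyl–aryl coupling. A bulky biaryl phosphine favours the linear (normal) prenyl product over the reverse-prenyl γ-product, and it occurs at both C–Br positions. No stereocentre is formed, and the E-enone is untouched. This step assumes the Suzuki conditions tolerate free phenols.

**Checks.**
- The target SMILES has a 4-hydroxy-3-prenylphenyl ring B and a 2,4-dihydroxy-5-prenylphenyl ketone ring A. This matches the position of each Br in **2**.
- Atom balance: C15H10Br2O4 + 2 C5H9 → C25H28O4.
- The only stereo-element is the E-alkene, which is set in Step 1 and not altered in Step 2.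

## Compound list
| # | Name | SMILES | Role |
|---|---|---|---|
| 1 | Stipulin, (E)-1-(2,4-dihydroxy-5-prenylphenyl)-3-(4-hydroxy-3-prenylphenyl)prop-2-en-1-one | `CC(C)=CCc1cc(/C=C/C(=O)c2cc(CC=C(C)C)c(O)cc2O)ccc1O` | target |
| 2 | (E)-1-(5-bromo-2,4-dihydroxyphenyl)-3-(3-bromo-4-hydroxyphenyl)prop-2-en-1-one | `O=C(/C=C/c1ccc(O)c(Br)c1)c1cc(Br)c(O)cc1O` | intermediate |
| 3 | 1-(5-bromo-2,4-dihydroxyphenyl)ethanone | `CC(=O)c1cc(Br)c(O)cc1O` | starting material |
| 4 | 3-bromo-4-hydroxybenzaldehyde | `O=Cc1ccc(O)c(Br)c1` | starting material |
| 5 | prenyl-Bpin (2-(3-methylbut-2-en-1-yl)-4,4,5,5-tetramethyl-1,3,2-dioxaborolane) | `CC(C)=CCB1OC(C)(C)C(C)(C)O1` | starting material (reagent) |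

## Totals
- Total step count: 2
- Longest linear sequence: 2 steps (**3** + **4** → **2** → **1**)

## Three most likely failure points
There are only two steps, so these are ranked failure modes across them.

1. **Step 2, α/γ regioselectivity and completion of the double coupling.** Prenyl-Bpin can give reverse-prenyl (γ) products, and the electron-rich bromophenols couple slowly.
   - Fallback: couple with allyl-Bpin, which has no regiochemistry issue, then cross-metathesize with 2-methyl-2-butene using Grubbs II to build the prenyl group.
2. **Step 2, base-induced cyclisation and phenol interference.** The hot aqueous K3PO4 can cyclise the 2'-hydroxychalcone to the flavanone and can poison the catalyst.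
   - Fallback: change the nucleophile to a Stille coupling with prenyltributylstannane under neutral conditions (Pd(PPh3)4, DMF, 80 °C).
3. **Step 1, Claisen–Schmidt on unprotected polyphenols.** Yields can be low because of phenoxide deactivation, flavanone formation and Cannizzaro-type side reactions.
   - Fallback: protect **3** and **4** as MOM ethers, condense them, run the Step 2 coupling on the protected dibromide, and remove the MOM groups with a mild acid (PPTS in t-BuOH or MeOH) that the prenyl groups survive.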